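**Assumption:** read from the SMILES, the target is the erythro (1S,2R) acetoxy/aryloxy pair with a (2R)-aryloxypropyl carbon; reagents that only protect, activate or acylate are given by name and SMILES and are not numbered.

## Retrosynthetic overview

1. Target ⇒ erythro benzylic alcohol (acetylation last) ⇒ chelation-controlled reduction of an α-aryloxy aryl ketone ⇒ Weinreb amide + 3,4,5-trimethoxyphenyl Grignard.
2. Ring B–O–CH(CH3) ether ⇒ Mitsunobu inversion of ethyl (S)-lactate, itself made by ketoreductase reduction of ethyl pyruvate.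
3. Ring A–O–CH(CH3) ether ⇒ Mitsunobu inversion of an (S)-1-arylpropan-2-ol with (E)-4-propenyl-2,6-dimethoxyphenol; the (S)-carbinol comes from ketoreductase reduction of the arylacetone (first stereocentre).
4. Arylacetone ⇐ 4-allyl-2,6-dimethoxyphenol (silylation, Wacker oxidation); propenylphenol ⇐ 4-bromo-2,6-dimethoxyphenol (Suzuki coupling).
5. No ring is formed: all three benzene rings are bought; assembly order is ring B unit → A–B ether → A–B–C.

## Route

**Step 1**
Reactants: 1 4-bromo-2,6-dimethoxyphenol; 2 (E)-prop-1-en-1-ylboronic acid pinacol ester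
Product: 3 (E)-2,6-dimethoxy-4-(prop-1-en-1-yl)phenol
Conditions: Pd(dppf)Cl2 (3 mol%), K2CO3, 1,4-dioxane/H2O 4:1, 85 °C
Reagents that add atoms: none
Why: Suzuki–Miyaura coupling transfers the alkenyl group with retention of the E geometry and tolerates the free phenol.

**Step 2**
Reactants: 4 4-allyl-2,6-dimethoxyphenol
Product: 5 (4-allyl-2,6-dimethoxyphenoxy)triisopropylsilane
Conditions: TIPSCl, imidazole, DMAP (cat.), DMF, 40 °C
Reagents that add atoms: triisopropylsilyl chloride, CC(C)[Si](Cl)(C(C)C)C(C)C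
Why: Silylation of the phenol gives a robust silyl ether that survives oxidation, buffer and Mitsunobu conditions and is later removed by fluoride without touching the propenyl group.

**Step 3**
Reactants: 5 (4-allyl-2,6-dimethoxyphenoxy)triisopropylsilane
Product: 6 1-[3,5-dimethoxy-4-(triisopropylsilyloxy)phenyl]propan-2-one
Conditions: PdCl2 (10 mol%), CuCl (co-catalyst), O2 (1 atm), DMF/H2O 7:1, rt
Reagents that add atoms: water, O
Why: Tsuji–Wacker oxidation (Markovnikov hydroxypalladation, then β-hydride elimination) converts the terminal allyl group into the methyl ketone.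

**Step 4**
Reactants: 6 1-[3,5-dimethoxy-4-(triisopropylsilyloxy)phenyl]propan-2-one
Product: 7 (2S)-1-[3,5-dimethoxy-4-(triisopropylsilyloxy)phenyl]propan-2-ol
Conditions: ketoreductase (Prelog-selective, NADP-dependent, panel hit), NADP+ (cat.), i-PrOH (15% v/v), KPi buffer pH 7.0, 30 °C
Reagents that add atoms: none
Why: Enzymatic asymmetric ketone reduction: the ketoreductase delivers hydride from NADPH to the Re face of the methyl/arylmethyl ketone (Prelog rule), setting the first stereocentre as S in high ee, with i-PrOH recycling the cofactor.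

**Step 5**
Reactants: 7 (2S)-1-[3,5-dimethoxy-4-(triisopropylsilyloxy)phenyl]propan-2-ol; 3 (E)-2,6-dimethoxy-4-(prop-1-en-1-yl)phenol
Product: 8 triisopropyl{4-[(2R)-2-{2,6-dimethoxy-4-[(E)-prop-1-en-1-yl]phenoxy}propyl]-2,6-dimethoxyphenoxy}silane
Conditions: PPh3, DIAD, THF (1 M), 0 °C → rt
Reagents that add atoms: none
Why: Mitsunobu etherification: the phenol (pKa about 10) displaces the alkoxyphosphonium by SN2 with clean inversion, turning the S carbinol into the R aryl ether.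

**Step 6**
Reactants: 8 triisopropyl{4-[(2R)-2-{2,6-dimethoxy-4-[(E)-prop-1-en-1-yl]phenoxy}propyl]-2,6-dimethoxyphenoxy}silane
Product: 9 4-[(2R)-2-{2,6-dimethoxy-4-[(E)-prop-1-en-1-yl]phenoxy}propyl]-2,6-dimethoxyphenol
Conditions: TBAF, AcOH (1:1), THF, 0 °C
Reagents that add atoms: none
Why: Buffered fluoride desilylation cleaves only the aryl silyl ether and leaves the alkyl aryl ether, the stereocentre and the alkene untouched.

**Step 7**
Reactants: 10 ethyl pyruvate
Product: 11 ethyl (2S)-2-hydroxypropanoate (ethyl (S)-lactate)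
Conditions: ketoreductase (Prelog-selective), NADP+ (cat.), i-PrOH, KPi buffer pH 6.5, 25 °C; extraction, distillation
Reagents that add atoms: none
Why: Enzymatic asymmetric reduction of the α-keto ester by Re-face hydride delivery gives the S hydroxy ester in high ee from an achiral precursor.

**Step 8**
Reactants: 9 4-[(2R)-2-{2,6-dimethoxy-4-[(E)-prop-1-en-1-yl]phenoxy}propyl]-2,6-dimethoxyphenol; 11 ethyl (2S)-2-hydroxypropanoate
Product: 12 ethyl (2R)-2-{4-[(2R)-2-{2,6-dimethoxy-4-[(E)-prop-1-en-1-yl]phenoxy}propyl]-2,6-dimethoxyphenoxy}propanoate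
Conditions: PPh3, DIAD, THF, 0 °C → rt
Reagents that add atoms: none
Why: Mitsunobu etherification of an activated lactate with a 2,6-dimethoxyphenol proceeds by SN2 inversion (S → R) and sets the second ether stereocentre.

**Step 9**
Reactants: 12 ethyl (2R)-2-{4-[(2R)-2-{2,6-dimethoxy-4-[(E)-prop-1-en-1-yl]phenoxy}propyl]-2,6-dimethoxyphenoxy}propanoate
Product: 13 (2R)-2-{4-[(2R)-2-{2,6-dimethoxy-4-[(E)-prop-1-en-1-yl]phenoxy}propyl]-2,6-dimethoxyphenoxy}-N-methoxy-N-methylpropanamide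
Conditions: MeNH(OMe)·HCl, i-PrMgCl, THF, −20 → −5 °C; 1 M HCl quench
Reagents that add atoms: N,O-dimethylhydroxylamine hydrochloride, CNOC.Cl
Why: Weinreb amide formation by aminolysis of the ester with the magnesium amide is fast at low temperature, so the α-aryloxy stereocentre is not epimerised.

**Step 10**
Reactants: 13 (2R)-2-{4-[(2R)-2-{2,6-dimethoxy-4-[(E)-prop-1-en-1-yl]phenoxy}propyl]-2,6-dimethoxyphenoxy}-N-methoxy-N-methylpropanamide; 14 5-bromo-1,2,3-trimethoxybenzene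
Product: 16 (2R)-2-{4-[(2R)-2-{2,6-dimethoxy-4-[(E)-prop-1-en-1-yl]phenoxy}propyl]-2,6-dimethoxyphenoxy}-1-(3,4,5-trimethoxyphenyl)propan-1-one, via 3,4,5-trimethoxyphenylmagnesium bromide 15 (not isolated)
Conditions: 14, Mg, THF, 45 °C; then 13, THF, 0 °C; cold 1 M HCl quench
Reagents that add atoms: none
Why: Weinreb ketone synthesis: the Grignard reagent adds once to give a stable magnesium chelate that releases the ketone only on acidic quench, avoiding over-addition and base-mediated epimerisation.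

**Step 11**
Reactants: 16 (2R)-2-{4-[(2R)-2-{2,6-dimethoxy-4-[(E)-prop-1-en-1-yl]phenoxy}propyl]-2,6-dimethoxyphenoxy}-1-(3,4,5-trimethoxyphenyl)propan-1-one
Product: 17 (1S,2R)-2-{4-[(2R)-2-{2,6-dimethoxy-4-[(E)-prop-1-en-1-yl]phenoxy}propyl]-2,6-dimethoxyphenoxy}-1-(3,4,5-trimethoxyphenyl)propan-1-ol
Conditions: Zn(BH4)2 (stock solution in Et2O), Et2O/CH2Cl2, −40 → −20 °C; H2O quench; chromatography
Reagents that add atoms: none
Why: Chelation-controlled (Cram-chelate) reduction: zinc bridges the carbonyl and the aryloxy/ortho-methoxy oxygens and hydride attacks from the side of the small C–H, giving the anti (erythro) 1S alcohol; the minor threo isomer is removed by chromatography.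

**Step 12**
Reactants: 17 (1S,2R)-2-{4-[(2R)-2-{2,6-dimethoxy-4-[(E)-prop-1-en-1-yl]phenoxy}propyl]-2,6-dimethoxyphenoxy}-1-(3,4,5-trimethoxyphenyl)propan-1-ol
Product: 18 (1S,2R)-2-{4-[(2R)-2-{2,6-dimethoxy-4-[(E)-prop-1-en-1-yl]phenoxy}propyl]-2,6-dimethoxyphenoxy}-1-(3,4,5-trimethoxyphenyl)propyl acetate
Conditions: Ac2O, pyridine, DMAP (cat.), CH2Cl2, rt
Reagents that add atoms: acetic anhydride, CC(=O)OC(C)=O
Why: DMAP-catalysed acetylation of the secondary benzylic alcohol occurs at oxygen with retention, giving the target.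

## Compound list

1 | 4-bromo-2,6-dimethoxyphenol | COc1cc(Br)cc(OC)c1O | starting material
2 | (E)-prop-1-en-1-ylboronic acid pinacol ester | C/C=C/B1OC(C)(C)C(C)(C)O1 | starting material
3 | (E)-2,6-dimethoxy-4-(prop-1-en-1-yl)phenol | C/C=C/c1cc(OC)c(O)c(OC)c1 | intermediate
4 | 4-allyl-2,6-dimethoxyphenol | C=CCc1cc(OC)c(O)c(OC)c1 | starting material
5 | (4-allyl-2,6-dimethoxyphenoxy)triisopropylsilane | C=CCc1cc(OC)c(O[Si](C(C)C)(C(C)C)C(C)C)c(OC)c1 | intermediate
6 | 1-[3,5-dimethoxy-4-(triisopropylsilyloxy)phenyl]propan-2-one | CC(=O)Cc1cc(OC)c(O[Si](C(C)C)(C(C)C)C(C)C)c(OC)c1 | intermediate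
7 | (2S)-1-[3,5-dimethoxy-4-(triisopropylsilyloxy)phenyl]propan-2-ol | C[C@H](O)Cc1cc(OC)c(O[Si](C(C)C)(C(C)C)C(C)C)c(OC)c1 | intermediate
8 | triisopropyl{4-[(2R)-2-{2,6-dimethoxy-4-[(E)-prop-1-en-1-yl]phenoxy}propyl]-2,6-dimethoxyphenoxy}silane | C/C=C/c1cc(OC)c(O[C@H](C)Cc2cc(OC)c(O[Si](C(C)C)(C(C)C)C(C)C)c(OC)c2)c(OC)c1 | intermediate
9 | 4-[(2R)-2-{2,6-dimethoxy-4-[(E)-prop-1-en-1-yl]phenoxy}propyl]-2,6-dimethoxyphenol | C/C=C/c1cc(OC)c(O[C@H](C)Cc2cc(OC)c(O)c(OC)c2)c(OC)c1 | intermediate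
10 | ethyl pyruvate (ethyl 2-oxopropanoate) | CCOC(=O)C(C)=O | starting material
11 | ethyl (2S)-2-hydroxypropanoate (ethyl (S)-lactate) | C[C@H](O)C(=O)OCC | intermediate
12 | ethyl (2R)-2-{4-[(2R)-2-{2,6-dimethoxy-4-[(E)-prop-1-en-1-yl]phenoxy}propyl]-2,6-dimethoxyphenoxy}propanoate | C/C=C/c1cc(OC)c(O[C@H](C)Cc2cc(OC)c(O[C@H](C)C(=O)OCC)c(OC)c2)c(OC)c1 | intermediate
13 | (2R)-2-{4-[(2R)-2-{2,6-dimethoxy-4-[(E)-prop-1-en-1-yl]phenoxy}propyl]-2,6-dimethoxyphenoxy}-N-methoxy-N-methylpropanamide | C/C=C/c1cc(OC)c(O[C@H](C)Cc2cc(OC)c(O[C@H](C)C(=O)N(C)OC)c(OC)c2)c(OC)c1 | intermediate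
14 | 5-bromo-1,2,3-trimethoxybenzene | COc1cc(Br)cc(OC)c1OC | starting material
15 | 3,4,5-trimethoxyphenylmagnesium bromide | COc1cc([Mg]Br)cc(OC)c1OC | intermediate
16 | (2R)-2-{4-[(2R)-2-{2,6-dimethoxy-4-[(E)-prop-1-en-1-yl]phenoxy}propyl]-2,6-dimethoxyphenoxy}-1-(3,4,5-trimethoxyphenyl)propan-1-one | C/C=C/c1cc(OC)c(O[C@H](C)Cc2cc(OC)c(O[C@H](C)C(=O)c3cc(OC)c(OC)c(OC)c3)c(OC)c2)c(OC)c1 | intermediate
17 | (1S,2R)-2-{4-[(2R)-2-{2,6-dimethoxy-4-[(E)-prop-1-en-1-yl]phenoxy}propyl]-2,6-dimethoxyphenoxy}-1-(3,4,5-trimethoxyphenyl)propan-1-ol | C/C=C/c1cc(OC)c(O[C@H](C)Cc2cc(OC)c(O[C@H](C)[C@@H](O)c3cc(OC)c(OC)c(OC)c3)c(OC)c2)c(OC)c1 | intermediate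
18 | (1S,2R)-2-{4-[(2R)-2-{2,6-dimethoxy-4-[(E)-prop-1-en-1-yl]phenoxy}propyl]-2,6-dimethoxyphenoxy}-1-(3,4,5-trimethoxyphenyl)propyl acetate | C/C=C/c1cc(OC)c(O[C@H](C)Cc2cc(OC)c(O[C@H](C)[C@@H](OC(C)=O)c3cc(OC)c(OC)c(OC)c3)c(OC)c2)c(OC)c1 | target

## Summary

Total step count: 12.
Longest linear sequence: 10 steps (steps 2, 3, 4, 5, 6, 8, 9, 10, 11, 12, from compound 4).

**Three steps most likely to fail**

Step 4 (the ketoreductase may accept the bulky, lipophilic silyl ether ketone poorly or with low ee). The fallback replaces asymmetric reduction by an enzymatic kinetic resolution; it sets out from 6 and comes back at 7. Ketone 6 is reduced with NaBH4 (MeOH, 0 °C) to racemic 1-[3,5-dimethoxy-4-(triisopropylsilyloxy)phenyl]propan-2-ol F1. F1 is then treated with a lipase (Candida antarctica lipase B, vinyl acetate, MTBE, 30 °C, about 55% conversion). By the Kazlauskas rule the R enantiomer is acylated to (2R)-1-[3,5-dimethoxy-4-(triisopropylsilyloxy)phenyl]propan-2-yl acetate F2, and the unreacted S alcohol is 7, separated by chromatography. F2 can be hydrolysed, oxidised back to 6 and recycled.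

Step 5 (Mitsunobu of a secondary homobenzylic alcohol with a hindered phenol; elimination to the conjugated arylpropene competes). The fallback abandons C–O bond formation at that carbinol and instead sets the ether stereocentre on lactate and then makes the aryl–CH2 bond; it sets out from 3 (with 11 and 1) and comes back at 8. Phenol 3 and ethyl (S)-lactate 11 give, under PPh3/DIAD with inversion, ethyl (2R)-2-{2,6-dimethoxy-4-[(E)-prop-1-en-1-yl]phenoxy}propanoate F3. LiAlH4 (THF, 0 °C) reduces it to (2R)-2-{2,6-dimethoxy-4-[(E)-prop-1-en-1-yl]phenoxy}propan-1-ol F4. TsCl/pyridine gives (2R)-2-{2,6-dimethoxy-4-[(E)-prop-1-en-1-yl]phenoxy}propyl 4-methylbenzenesulfonate F5. In parallel, 1 is silylated (TIPSCl, imidazole) to (4-bromo-2,6-dimethoxyphenoxy)triisopropylsilane F6 and converted with Mg in THF into [3,5-dimethoxy-4-(triisopropylsilyloxy)phenyl]magnesium bromide F7. Copper-catalysed coupling of F7 with F5 (CuI 10 mol%, THF, −20 °C → rt) forms the C–C bond without touching the stereocentre and delivers 8.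

Step 11 (the diastereoselectivity of the ketone reduction may be low). The fallback reverses the order in which H and aryl are introduced, so that Felkin–Anh rather than chelation control leads to the erythro isomer; it sets out from 13 (with 15) and comes back at 17. Weinreb amide 13 is reduced with DIBAL-H (THF, −78 °C) to (2R)-2-{4-[(2R)-2-{2,6-dimethoxy-4-[(E)-prop-1-en-1-yl]phenoxy}propyl]-2,6-dimethoxyphenoxy}propanal F8, used crude. Grignard 15 is transmetalated with ClTi(Oi-Pr)3 to (3,4,5-trimethoxyphenyl)titanium triisopropoxide F9. This non-chelating, weakly basic aryl donor adds to F8 at −78 → −20 °C anti to the aryloxy group (Felkin–Anh), giving the (1S,2R) alcohol 17 directly.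

## Further compounds

F1 | step 4 | rac-1-[3,5-dimethoxy-4-(triisopropylsilyloxy)phenyl]propan-2-ol | CC(O)Cc1cc(OC)c(O[Si](C(C)C)(C(C)C)C(C)C)c(OC)c1
F2 | step 4 | (2R)-1-[3,5-dimethoxy-4-(triisopropylsilyloxy)phenyl]propan-2-yl acetate | C[C@@H](OC(C)=O)Cc1cc(OC)c(O[Si](C(C)C)(C(C)C)C(C)C)c(OC)c1
F3 | step 5 | ethyl (2R)-2-{2,6-dimethoxy-4-[(E)-prop-1-en-1-yl]phenoxy}propanoate | C/C=C/c1cc(OC)c(O[C@H](C)C(=O)OCC)c(OC)c1
F4 | step 5 | (2R)-2-{2,6-dimethoxy-4-[(E)-prop-1-en-1-yl]phenoxy}propan-1-ol | C/C=C/c1cc(OC)c(O[C@H](C)CO)c(OC)c1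
F5 | step 5 | (2R)-2-{2,6-dimethoxy-4-[(E)-prop-1-en-1-yl]phenoxy}propyl 4-methylbenzenesulfonate | C/C=C/c1cc(OC)c(O[C@H](C)COS(=O)(=O)c2ccc(C)cc2)c(OC)c1
F6 | step 5 | (4-bromo-2,6-dimethoxyphenoxy)triisopropylsilane | COc1cc(Br)cc(OC)c1O[Si](C(C)C)(C(C)C)C(C)C
F7 | step 5 | [3,5-dimethoxy-4-(triisopropylsilyloxy)phenyl]magnesium bromide | COc1cc([Mg]Br)cc(OC)c1O[Si](C(C)C)(C(C)C)C(C)C
F8 | step 11 | (2R)-2-{4-[(2R)-2-{2,6-dimethoxy-4-[(E)-prop-1-en-1-yl]phenoxy}propyl]-2,6-dimethoxyphenoxy}propanal | C/C=C/c1cc(OC)c(O[C@H](C)Cc2cc(OC)c(O[C@H](C)C=O)c(OC)c2)c(OC)c1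
F9 | step 11 | (3,4,5-trimethoxyphenyl)titanium triisopropoxide | COc1cc([Ti](OC(C)C)(OC(C)C)OC(C)C)cc(OC)c1OC
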